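Remark on the chemistry: in step 6 the enantiomer of the phosphoric acid that leads to the (2R,3S,4R) adduct is the one used.

## Analysis of the target

Target 17 is a trans-dihydroflavonol (a 3-hydroxychroman-4-one). Ring A (C4a, C5–C8, C8a) is a phloroglucinol nucleus with a free 5-OH chelated to the C4 carbonyl and a prenyl ether on O7. Ring C (O1, C2, C3, C4, C4a, C8a) is the dihydropyranone, and ring B on C2 is a guaiacyl group (3'-OMe, 4'-OH). The only stereocentres are C2 (R) and C3 (R), contiguous, with the aryl group and the hydroxyl trans and diequatorial, which is also the more stable relative arrangement. Both centres are labile once the ketone exists: C3–H is alpha to C4=O, and the O1–C2 bond of a beta-aryloxy ketone opens by retro-oxa-Michael reaction under base, so base can epimerise or racemise the compound and, with air, take it to the flavonol. The prenyl ether does not tolerate hydrogenolysis, strong acid or quinone oxidants, and it must sit on O7 alone among four hydroxyls. The difficulty is therefore absolute control of C2 and C3 with no resident stereocentre to lean on, in a framework that allows little base, together with differentiation of the hydroxyls. The strategy rests on ring C: the unit O1–C8a–C4a–C4, with C4 at the aldehyde oxidation level, is the heterodiene of an ortho-quinone methide, and the unit C2–C3 with its trans aryl and oxygen substituents is an E-configured beta-acyloxystyrene. One [4+2] union of the two forms C3–C4 and O1–C2, closes ring C and sets both stereocentres.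

## Retrosynthetic reasoning

The O7–prenyl bond is cut first, leading from 17 back to the tetrahydroxy compound 15 and prenyl bromide 16. The prenyl ether would not survive the hydrogenolysis and oxidation steps that precede it, so it can only be introduced at the end. The forward step has to alkylate O7 alone; the 7-OH, para to the C4 carbonyl, is by far the most acidic hydroxyl of 15, and that acidity is what the step relies on.

The three free phenols of 15 are traced back to the tribenzyl ether 14. Benzyl ethers are chosen because they survive acid, base and a quinone oxidant and leave under neutral hydrogenolysis, which does not disturb the base-sensitive C2/C3 pair.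

The C4 carbonyl of 14 is traced back to a C4 methyl ether, compound 12, through the hemiketal 13. The cycloaddition delivers C4 at the ether level, one oxidation state too low. The C4–H bond is benzylic to the trioxygenated ring A and alpha to an ether oxygen, so a hydride-abstracting quinone can remove it selectively; this step also erases the C4 stereocentre, so its configuration never needs to be controlled.

The free 3-OH of 12 is traced back to the benzoate 11. The ester is removed before the oxidation, not after it: at the flavan stage neither C2 nor C3 is acidic, whereas an ester cleavage on the ketone would expose the alpha-acyloxy ketone to alkoxide.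

The key disconnection cuts C3–C4 and O1–C2 of 11 and leads to the phenol acetal 3 and the enol benzoate 9 through the ortho-quinone methide 10. These two bonds are cut because both fragments are then achiral, easily made aromatics, because ring A stays aromatic throughout, and because a single catalytic step closes ring C and sets C2 and C3. The forward reaction must place the aryl group at C2 and not C3, keep aryl and acyloxy trans, and select one enantiomer.

Acetal 3 is traced back to the salicylaldehyde 2 and from there to 2,4,6-trihydroxybenzaldehyde 1. The chelated ortho-hydroxyl of 1 is the one that resists alkylation, and that is the hydroxyl the quinone methide needs free.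

Enol benzoate 9 is cut at its vinyl C–O bond to the alkenyltrifluoroborate 7 and benzoic acid 8, and 7 is traced through the pinacol boronate 6 to O-benzylvanillin 4 and the geminal diboron reagent 5. Acylating an arylacetaldehyde enolate would be shorter on paper, but it does not control the alkene geometry. The boron route fixes the E geometry at the olefination and transfers it stereospecifically in the C–O coupling.

## Alternatives that were turned down

Alternative 1: The disconnection is in ring A, at C4a–C5, so that the aromatic ring is made last. The precursor is the stereodefined ring C pyranone A1, which carries the three missing ring A carbons as an acetoacetate chain on C8a. In the forward key step a dienolate of A1 attacks the terminal ester through C4a, the alkoxide leaves and enolisation aromatises ring A to the dihydroxy compound A2. In its favour, the step is biomimetic, C2 and C3 are set earlier by conventional acyclic chemistry, and A2 emerges with 5-OH and 7-OH free while O3 and O4' are still benzylated. Prenylation of O7 would then compete only with the chelated 5-OH, which is more secure than the final step of the chosen route. Against it, A1 needs a long linear synthesis. The polyanion conditions act on a 3-alkoxy-2-aryl-dihydropyranone that can epimerise at C3 or open by retro-oxa-Michael reaction. The most acidic methylene of the chain can also fold in the aldol sense onto the C4 ketone instead of the Claisen sense. Finally, the two remaining benzyl ethers could not be removed by hydrogenolysis once the prenyl group is in place, so the protecting-group advantage is lost without redesign. The chosen strategy buys ring A aromatic, is convergent from two short fragments and creates both stereocentres catalytically in one step.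

Alternative 2: The disconnection is C3–C4, leading to the dialdehyde A3, in which the ring A aldehyde is tethered through O1 to an alpha-aryl acetaldehyde. In the forward key step a chiral N-heterocyclic carbene turns the ring A aldehyde into an acyl-anion equivalent that adds to the aliphatic aldehyde, closing ring C and giving A4, which is the same compound as 14. On step economy after ring closure this alternative is stronger: C3 and C4 arrive at their final oxidation levels and steps 7 and 8 of the chosen route would not be needed. Against it, the C2 stereocentre of A3 is an alpha-aryl, alpha-aryloxy aldehyde centre that enolises very easily and would racemise under the basic carbene conditions, and making A3 enantioenriched is itself a problem. The carbene must also engage the hindered, electron-rich, doubly ortho-substituted aromatic aldehyde in preference to the unhindered aliphatic one; the opposite polarity gives the isomeric 4-hydroxychroman-3-one. The alpha-ketol product can isomerise under the same conditions. The chosen strategy takes two more steps after ring closure but sets C2 and C3 together from precursors that have no stereocentre to lose.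

Alternative 3: The disconnection cuts O1–C8a and C4–C4a, leading to the aryne precursor A5 and the anti-configured hydroxy ester A6. In the forward key step the benzylic alkoxide of A6 adds to the aryne released from A5 at the carbon remote from the flanking benzyloxy group, and the aryl anion formed next to that group acylates on the ester, closing ring C to the tetrabenzyl ether A7. In its favour, the route is convergent, both stereocentres are imported from an acyclic compound without any new asymmetric step, the innate regiochemistry of a 3-alkoxyaryne fits the target, and A7 needs only hydrogenolysis and prenylation. On stereochemical security and on the number of steps after ring closure it is as strong as or stronger than the chosen route. Against it, the anti-diol pattern of A6 is not the one that dihydroxylation of an E-cinnamate gives, so it needs an inversion or an anti-selective glycolate aldol plus differentiation of the two hydroxyls, and A5 takes several steps. In additions of alcohols to arynes the aryl anion is usually quenched by proton transfer before it can acylate, which would give an uncyclised aryl ether. The beta-alkoxide of A6 can also undergo retro-aldol cleavage, and its alpha-centre can epimerise under the basic fluoride conditions. The chosen strategy has simpler precursors and a shorter overall sequence, and its risk is concentrated in one catalytic step.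

Key step: step 6

## Route

Step 1
Reactants: 1 2,4,6-trihydroxybenzaldehyde
Product: 2 2,4-bis(benzyloxy)-6-hydroxybenzaldehyde
Conditions: BnBr (2.1 equiv), K2CO3 (2.2 equiv), DMF, 0 °C → rt
Reagents that add atoms: benzyl bromide, BrCc1ccccc1
Why: Williamson etherification; the 4-OH and one ortho-OH react, and the remaining ortho-OH is held in a six-membered hydrogen bond to the formyl oxygen and is much less nucleophilic, so the reaction should stop at the dibenzyl ether.

Step 2
Reactants: 2 2,4-bis(benzyloxy)-6-hydroxybenzaldehyde
Product: 3 3,5-bis(benzyloxy)-2-(dimethoxymethyl)phenol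
Conditions: HC(OMe)3, MeOH, PPTS (cat.), rt; then Et3N, concentrate, use without chromatography
Reagents that add atoms: trimethyl orthoformate, COC(OC)OC; methanol, CO
Why: Acid-catalysed acetalisation driven by the orthoester as water scavenger; the acid is neutralised with amine before concentration because an ortho-hydroxybenzaldehyde acetal of this electron-rich ring ionises easily.

Step 3
Reactants: 4 4-(benzyloxy)-3-methoxybenzaldehyde (O-benzylvanillin); 5 2,2'-methylenebis(4,4,5,5-tetramethyl-1,3,2-dioxaborolane)
Product: 6 2-[(E)-2-(4-benzyloxy-3-methoxyphenyl)ethenyl]-4,4,5,5-tetramethyl-1,3,2-dioxaborolane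
Conditions: lithium 2,2,6,6-tetramethylpiperidide (LiTMP), THF, 0 °C; then 4, −78 °C → rt; aq. NH4Cl
Reagents that add atoms: none
Why: Boron–Wittig olefination; the lithiated geminal diboronate adds to the aldehyde and the alkoxide eliminates with the boron that leaves the aryl group and the remaining boryl group trans, so the E alkenylboronate is expected.

Step 4
Reactants: 6 2-[(E)-2-(4-benzyloxy-3-methoxyphenyl)ethenyl]-4,4,5,5-tetramethyl-1,3,2-dioxaborolane
Product: 7 potassium [(E)-2-(4-benzyloxy-3-methoxyphenyl)ethenyl]trifluoroborate
Conditions: KHF2 (aq.), MeOH, rt; precipitation from acetone/Et2O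
Reagents that add atoms: potassium hydrogen difluoride, [K+].F[H-]F
Why: Ligand exchange on boron by bifluoride gives the crystalline, bench-stable trifluoroborate, the boron partner best suited to the copper coupling; the alkene geometry is untouched.

Step 5
Reactants: 7 potassium [(E)-2-(4-benzyloxy-3-methoxyphenyl)ethenyl]trifluoroborate; 8 benzoic acid
Product: 9 (E)-2-(4-benzyloxy-3-methoxyphenyl)ethenyl benzoate
Conditions: CuBr (10 mol%), DMAP (20 mol%), 4 Å MS, O2 (1 atm), MeCN, 60 °C
Reagents that add atoms: none
Why: Chan–Lam-type oxidative C–O coupling; transmetalation of the alkenyl group to a divalent copper benzoate, oxidation to trivalent copper and C–O reductive elimination proceed with retention at the alkene, so the E geometry of 7 is carried into the enol ester.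

Step 6
Reactants: 3 3,5-bis(benzyloxy)-2-(dimethoxymethyl)phenol; 9 (E)-2-(4-benzyloxy-3-methoxyphenyl)ethenyl benzoate
Product: 11 (2R,3S,4R)-5,7-bis(benzyloxy)-2-(4-benzyloxy-3-methoxyphenyl)-4-methoxy-3,4-dihydro-2H-chromen-3-yl benzoate (all-trans), via ortho-quinone methide 10 (not isolated)
Conditions: TRIP [3,3'-bis(2,4,6-triisopropylphenyl)-1,1'-binaphthyl-2,2'-diyl hydrogen phosphate] (10 mol%, using the enantiomer that gives 11), 5 Å MS, toluene, 0 °C → rt, slow addition of 3
Reagents that add atoms: none
Why: The acid protonates one acetal oxygen of 3, methanol leaves with help from the ortho-hydroxyl, and the 4-methoxy ortho-quinone methide 10 stays hydrogen-bonded and ion-paired to the chiral phosphate. The alkene carbon of 9 that bears the benzoate attacks the methide carbon to form C3–C4, and the benzylic positive charge developing at C2 is captured by the dienone oxygen to form O1–C2, so ring C closes in an asynchronous inverse-demand oxa-[4+2] cycloaddition, suprafacial on both partners (in the stepwise limit, a six-membered capture of the cation by the phenol oxygen). The closest known reaction type is the chiral-phosphoric-acid-catalysed [4+2] cycloaddition of ortho-quinone methides generated in situ with styrenes and enol derivatives, together with the acid-promoted union of salicylaldehyde acetals and styrenes to 4-alkoxy-2-arylchromans. The trans relation of C2 and C3 is inherited from the E alkene, and a stepwise path converges on the same diequatorial arrangement at ring closure. C4 is set by the E geometry of the methide and the aryl-endo approach, which put the methoxy group trans to the benzoate; this centre is removed in step 8, so its selectivity is not critical. The absolute configuration at C2 and C3 is controlled by the 2,4,6-triisopropylphenyl groups of the phosphate, which shield one face of the bound methide. The step needs regioselectivity (aryl at C2), which the para-benzyloxy group secures because it stabilises positive charge at C2 far better than the weakly donating benzoyloxy group could at C3. It also needs chemoselectivity against self-condensation of 10, which slow addition of 3 and removal of methanol by the sieves should secure.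

Step 7
Reactants: 11 (2R,3S,4R)-5,7-bis(benzyloxy)-2-(4-benzyloxy-3-methoxyphenyl)-4-methoxy-3,4-dihydro-2H-chromen-3-yl benzoate
Product: 12 (2R,3S,4R)-5,7-bis(benzyloxy)-2-(4-benzyloxy-3-methoxyphenyl)-4-methoxy-3,4-dihydro-2H-chromen-3-ol
Conditions: NaOMe (cat.), MeOH/THF, rt
Reagents that add atoms: none
Why: Zemplén-type transesterification of the secondary benzoate; with no carbonyl in the ring neither C2 nor C3 can epimerise, and the benzyl ethers and the C4 methyl ether are inert to methoxide.

Step 8
Reactants: 12 (2R,3S,4R)-5,7-bis(benzyloxy)-2-(4-benzyloxy-3-methoxyphenyl)-4-methoxy-3,4-dihydro-2H-chromen-3-ol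
Product: 14 (2R,3R)-5,7-bis(benzyloxy)-2-(4-benzyloxy-3-methoxyphenyl)-3-hydroxy-2,3-dihydro-4H-chromen-4-one, via C4 hemiketal 13 (not isolated)
Conditions: DDQ (1.3 equiv), CH2Cl2/H2O (10:1), 0 °C → rt
Reagents that add atoms: water, O
Why: Oxidative cleavage of an electron-rich benzylic ether by DDQ; hydride abstraction from the pseudo-axial C4–H, activated by the trioxygenated ring A and the methoxy group, gives a stabilised cation, water adds to the hemiketal 13 and loss of methanol leaves the ketone, which deactivates ring A so that the oxidation should stop there. C2 and C3 are not touched; their descriptors become (2R,3R) only because the ranking of the substituents at C3 changes.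

Step 9
Reactants: 14 (2R,3R)-5,7-bis(benzyloxy)-2-(4-benzyloxy-3-methoxyphenyl)-3-hydroxy-2,3-dihydro-4H-chromen-4-one
Product: 15 (2R,3R)-3,5,7-trihydroxy-2-(4-hydroxy-3-methoxyphenyl)-2,3-dihydro-4H-chromen-4-one
Conditions: H2 (1 atm), Pd/C (10% palladium on carbon), EtOAc/MeOH, rt
Reagents that add atoms: none
Why: Hydrogenolysis of the three aryl benzyl ethers under neutral conditions; the chelated aryl ketone and the secondary alcohol should not be reduced at atmospheric pressure and room temperature, and no base is present to disturb C2 or C3.

Step 10
Reactants: 15 (2R,3R)-3,5,7-trihydroxy-2-(4-hydroxy-3-methoxyphenyl)-2,3-dihydro-4H-chromen-4-one; 16 1-bromo-3-methylbut-2-ene (prenyl bromide)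
Product: 17 (2R,3R)-3,5-dihydroxy-2-(4-hydroxy-3-methoxyphenyl)-7-[(3-methylbut-2-en-1-yl)oxy]-2,3-dihydro-4H-chromen-4-one
Conditions: K2CO3 (1.05 equiv), 16 (1.1 equiv), acetone, rt, argon
Reagents that add atoms: none
Why: Williamson etherification under acidity control; the 7-OH is a vinylogous carboxylic acid through the C4 carbonyl and is deprotonated first by one equivalent of weak base, the 5-OH is chelated, the 4'-OH is a weaker acid and the 3-OH is an alcohol, so O7 should be alkylated selectively.

## Compound list

1 | 2,4,6-trihydroxybenzaldehyde | O=Cc1c(O)cc(O)cc1O | starting material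
2 | 2,4-bis(benzyloxy)-6-hydroxybenzaldehyde | O=Cc1c(O)cc(OCc2ccccc2)cc1OCc1ccccc1 | intermediate
3 | 3,5-bis(benzyloxy)-2-(dimethoxymethyl)phenol | COC(OC)c1c(O)cc(OCc2ccccc2)cc1OCc1ccccc1 | intermediate
4 | 4-(benzyloxy)-3-methoxybenzaldehyde (O-benzylvanillin) | COc1cc(C=O)ccc1OCc1ccccc1 | starting material
5 | 2,2'-methylenebis(4,4,5,5-tetramethyl-1,3,2-dioxaborolane) | CC1(C)OB(CB2OC(C)(C)C(C)(C)O2)OC1(C)C | starting material
6 | 2-[(E)-2-(4-benzyloxy-3-methoxyphenyl)ethenyl]-4,4,5,5-tetramethyl-1,3,2-dioxaborolane | COc1cc(/C=C/B2OC(C)(C)C(C)(C)O2)ccc1OCc1ccccc1 | intermediate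
7 | potassium [(E)-2-(4-benzyloxy-3-methoxyphenyl)ethenyl]trifluoroborate | COc1cc(/C=C/[B-](F)(F)F)ccc1OCc1ccccc1.[K+] | intermediate
8 | benzoic acid | OC(=O)c1ccccc1 | starting material
9 | (E)-2-(4-benzyloxy-3-methoxyphenyl)ethenyl benzoate | COc1cc(/C=C/OC(=O)c2ccccc2)ccc1OCc1ccccc1 | intermediate
10 | (6E)-3,5-bis(benzyloxy)-6-(methoxymethylidene)cyclohexa-2,4-dien-1-one (4-methoxy ortho-quinone methide, not isolated) | CO/C=C1/C(=O)C=C(OCc2ccccc2)C=C1OCc1ccccc1 | intermediate
11 | (2R,3S,4R)-5,7-bis(benzyloxy)-2-(4-benzyloxy-3-methoxyphenyl)-4-methoxy-3,4-dihydro-2H-chromen-3-yl benzoate | COc1cc([C@H]2Oc3cc(OCc4ccccc4)cc(OCc4ccccc4)c3[C@@H](OC)[C@@H]2OC(=O)c2ccccc2)ccc1OCc1ccccc1 | intermediate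
12 | (2R,3S,4R)-5,7-bis(benzyloxy)-2-(4-benzyloxy-3-methoxyphenyl)-4-methoxy-3,4-dihydro-2H-chromen-3-ol | COc1cc([C@H]2Oc3cc(OCc4ccccc4)cc(OCc4ccccc4)c3[C@@H](OC)[C@@H]2O)ccc1OCc1ccccc1 | intermediate
13 | (2R,3R)-5,7-bis(benzyloxy)-2-(4-benzyloxy-3-methoxyphenyl)-4-methoxy-3,4-dihydro-2H-chromene-3,4-diol (C4 hemiketal, either configuration at C4, not isolated) | COc1cc([C@H]2Oc3cc(OCc4ccccc4)cc(OCc4ccccc4)c3C(O)(OC)[C@@H]2O)ccc1OCc1ccccc1 | intermediate
14 | (2R,3R)-5,7-bis(benzyloxy)-2-(4-benzyloxy-3-methoxyphenyl)-3-hydroxy-2,3-dihydro-4H-chromen-4-one | COc1cc([C@H]2Oc3cc(OCc4ccccc4)cc(OCc4ccccc4)c3C(=O)[C@@H]2O)ccc1OCc1ccccc1 | intermediate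
15 | (2R,3R)-3,5,7-trihydroxy-2-(4-hydroxy-3-methoxyphenyl)-2,3-dihydro-4H-chromen-4-one | COc1cc([C@H]2Oc3cc(O)cc(O)c3C(=O)[C@@H]2O)ccc1O | intermediate
16 | 1-bromo-3-methylbut-2-ene (prenyl bromide) | CC(C)=CCBr | starting material
17 | (2R,3R)-3,5-dihydroxy-2-(4-hydroxy-3-methoxyphenyl)-7-[(3-methylbut-2-en-1-yl)oxy]-2,3-dihydro-4H-chromen-4-one | COc1cc([C@H]2Oc3cc(OCC=C(C)C)cc(O)c3C(=O)[C@@H]2O)ccc1O | target

## Step count and risk

Total step count: 10. Longest linear sequence: 8 steps (steps 3, 4, 5, 6, 7, 8, 9, 10, from 4). The ring A branch (steps 1 and 2) joins at step 6.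

Least certain steps:

Step 6 (key step). The acyloxy group makes the alkene of 9 a weak nucleophile, so C3–C4 bond formation may be slower than self-condensation of the quinone methide or its return to the acetal. Enantioselectivity may also erode if the strongly stabilised oxocarbenium ion escapes the chiral ion pair, and acyl transfer from the enol ester to the phenol is conceivable. The fallback keeps ring A and the quinone methide but moves the C3 oxygen to a later step. It sets out from 3 and 4 and returns at 14.
- Wittig methylenation of 4 (methyltriphenylphosphonium bromide, potassium tert-butoxide) gives 1-(benzyloxy)-4-ethenyl-2-methoxybenzene F1.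
- The same acid-catalysed cycloaddition of 3 with this more nucleophilic styrene, the best-precedented pairing, should give, with the required TRIP enantiomer, the 2,4-cis flavan (2S,4S)-5,7-bis(benzyloxy)-2-(4-benzyloxy-3-methoxyphenyl)-4-methoxy-3,4-dihydro-2H-chromene F2.
- DDQ in wet dichloromethane oxidises C4 to the flavanone (2S)-5,7-bis(benzyloxy)-2-(4-benzyloxy-3-methoxyphenyl)-2,3-dihydro-4H-chromen-4-one F3.
- Soft enolisation (TMSOTf, Et3N) gives the silyl enol ether (2S)-5,7-bis(benzyloxy)-2-(4-benzyloxy-3-methoxyphenyl)-4-(trimethylsilyloxy)-2H-chromene F4.
- Rubottom oxidation with dimethyldioxirane, anti to the C2 aryl group, followed by mild acidic work-up, installs the 3-hydroxyl trans and gives 14.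

The C2 descriptor changes from S to R along this path only through substituent ranking.

Step 8. Hydride abstraction could occur at C2, which is benzylic to the dialkoxyphenyl ring B, leading to ring opening. The oxidation could also stall if a C4 epimer cannot align its C–H bond with ring A. The fallback sets out from 12 and returns at 14. Aqueous acid solvolysis of the C4 methyl ether (p-TsOH, THF/H2O) through the ring A stabilised cation gives (2R,3S)-5,7-bis(benzyloxy)-2-(4-benzyloxy-3-methoxyphenyl)-3,4-dihydro-2H-chromene-3,4-diol F5 as a mixture of C4 epimers. MnO2 in dichloromethane then oxidises the benzylic C4 alcohol selectively in the presence of the aliphatic 3-OH and gives 14.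

Step 10. Over-alkylation at the 4'-phenol, and base-induced retro-oxa-Michael opening with loss of configuration at C2 and C3 or air oxidation to the flavonol, are the likely failures. The fallback sets out from 15 and returns at 17. It replaces the phenoxide alkylation by a Mitsunobu etherification with 3-methylbut-2-en-1-ol, PPh3 and diisopropyl azodicarboxylate in THF at 0 °C. This runs without added base and also discriminates the hydroxyls by acidity. No new compound arises on this path (F0).

Step 2. Acetalisation may be incomplete because the aldehyde is hydrogen-bonded and electronically a vinylogous ester, and the phenol acetal may ionise and revert during isolation. The fallback sets out from 2 and returns at 3.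
- Acetylation (Ac2O, pyridine) removes the hydrogen bond and gives 3,5-bis(benzyloxy)-2-formylphenyl acetate F6.
- Acetalisation as in step 2 gives the phenol-free, more robust acetal 3,5-bis(benzyloxy)-2-(dimethoxymethyl)phenyl acetate F7.
- K2CO3 in MeOH at 0 °C cleaves the aryl acetate under purely basic conditions and releases 3 immediately before step 6.

Step 5. Protodeboronation or oxidative homocoupling of the electron-rich styryl boron species may outrun C–O bond formation. The fallback sets out from 4 and returns at 9.
- Wittig reaction with (methoxymethyl)triphenylphosphonium chloride and potassium tert-butoxide gives 1-(benzyloxy)-2-methoxy-4-(2-methoxyethenyl)benzene F8 as an E/Z mixture.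
- Aqueous acid hydrolysis gives 2-(4-benzyloxy-3-methoxyphenyl)acetaldehyde F9.
- O-benzoylation of its enolate (benzoyl chloride, Et3N, DMAP) gives 9 together with (Z)-2-(4-benzyloxy-3-methoxyphenyl)ethenyl benzoate F10.
- Iodine-catalysed equilibration and crystallisation should enrich the E isomer 9.

## Further compounds

F1 | step 6 | 1-(benzyloxy)-4-ethenyl-2-methoxybenzene | COc1cc(C=C)ccc1OCc1ccccc1
F2 | step 6 | (2S,4S)-5,7-bis(benzyloxy)-2-(4-benzyloxy-3-methoxyphenyl)-4-methoxy-3,4-dihydro-2H-chromene | COc1cc([C@H]2Oc3cc(OCc4ccccc4)cc(OCc4ccccc4)c3[C@@H](OC)C2)ccc1OCc1ccccc1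
F3 | step 6 | (2S)-5,7-bis(benzyloxy)-2-(4-benzyloxy-3-methoxyphenyl)-2,3-dihydro-4H-chromen-4-one | COc1cc([C@H]2Oc3cc(OCc4ccccc4)cc(OCc4ccccc4)c3C(=O)C2)ccc1OCc1ccccc1
F4 | step 6 | (2S)-5,7-bis(benzyloxy)-2-(4-benzyloxy-3-methoxyphenyl)-4-(trimethylsilyloxy)-2H-chromene | COc1cc([C@H]2Oc3cc(OCc4ccccc4)cc(OCc4ccccc4)c3C(O[Si](C)(C)C)=C2)ccc1OCc1ccccc1
F5 | step 8 | (2R,3S)-5,7-bis(benzyloxy)-2-(4-benzyloxy-3-methoxyphenyl)-3,4-dihydro-2H-chromene-3,4-diol (C4 epimers) | COc1cc([C@H]2Oc3cc(OCc4ccccc4)cc(OCc4ccccc4)c3C(O)[C@@H]2O)ccc1OCc1ccccc1
F0 | step 10 | none | none
F6 | step 2 | 3,5-bis(benzyloxy)-2-formylphenyl acetate | CC(=O)Oc1cc(OCc2ccccc2)cc(OCc2ccccc2)c1C=O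
F7 | step 2 | 3,5-bis(benzyloxy)-2-(dimethoxymethyl)phenyl acetate | COC(OC)c1c(OC(C)=O)cc(OCc2ccccc2)cc1OCc1ccccc1
F8 | step 5 | 1-(benzyloxy)-2-methoxy-4-(2-methoxyethenyl)benzene (E/Z mixture) | COC=Cc1ccc(OCc2ccccc2)c(OC)c1
F9 | step 5 | 2-(4-benzyloxy-3-methoxyphenyl)acetaldehyde | COc1cc(CC=O)ccc1OCc1ccccc1
F10 | step 5 | (Z)-2-(4-benzyloxy-3-methoxyphenyl)ethenyl benzoate | COc1cc(/C=C\OC(=O)c2ccccc2)ccc1OCc1ccccc1
A1 | alternative 1 | methyl 4-[(2R,3R)-3-(benzyloxy)-2-(4-benzyloxy-3-methoxyphenyl)-4-oxo-3,4-dihydro-2H-pyran-6-yl]-3-oxobutanoate | COc1cc([C@H]2OC(CC(=O)CC(=O)OC)=CC(=O)[C@@H]2OCc2ccccc2)ccc1OCc1ccccc1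
A2 | alternative 1 | (2R,3R)-3-(benzyloxy)-2-(4-benzyloxy-3-methoxyphenyl)-5,7-dihydroxy-2,3-dihydro-4H-chromen-4-one | COc1cc([C@H]2Oc3cc(O)cc(O)c3C(=O)[C@@H]2OCc2ccccc2)ccc1OCc1ccccc1
A3 | alternative 2 | (2R)-2-[3,5-bis(benzyloxy)-2-formylphenoxy]-2-(4-benzyloxy-3-methoxyphenyl)acetaldehyde | COc1cc([C@H](C=O)Oc2cc(OCc3ccccc3)cc(OCc3ccccc3)c2C=O)ccc1OCc1ccccc1
A4 | alternative 2 | (2R,3R)-5,7-bis(benzyloxy)-2-(4-benzyloxy-3-methoxyphenyl)-3-hydroxy-2,3-dihydro-4H-chromen-4-one | COc1cc([C@H]2Oc3cc(OCc4ccccc4)cc(OCc4ccccc4)c3C(=O)[C@@H]2O)ccc1OCc1ccccc1
A5 | alternative 3 | 3,5-bis(benzyloxy)-2-(trimethylsilyl)phenyl trifluoromethanesulfonate | C[Si](C)(C)c1c(OS(=O)(=O)C(F)(F)F)cc(OCc2ccccc2)cc1OCc1ccccc1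
A6 | alternative 3 | methyl (2R,3R)-2-(benzyloxy)-3-(4-benzyloxy-3-methoxyphenyl)-3-hydroxypropanoate | COc1cc([C@@H](O)[C@@H](OCc2ccccc2)C(=O)OC)ccc1OCc1ccccc1
A7 | alternative 3 | (2R,3R)-3,5,7-tris(benzyloxy)-2-(4-benzyloxy-3-methoxyphenyl)-2,3-dihydro-4H-chromen-4-one | COc1cc([C@H]2Oc3cc(OCc4ccccc4)cc(OCc4ccccc4)c3C(=O)[C@@H]2OCc2ccccc2)ccc1OCc1ccccc1
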